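## Structural features

The target 25 is a chroman. Benzene ring A is fused through C4a–C8a to dihydropyran ring B, which holds O1, the gem-dimethyl carbon C2, the secondary carbinol C3 and the benzylic methylene C4. Ring A is pentasubstituted and only C6 is free: C8a carries O1, C8 the prenyl group, C7 a free phenol, C5 the (E)-styryl group and C4a the C4 methylene. The two oxygens are therefore meta to each other with the prenyl carbon between them. C3 (R) is the only stereocentre and has no stereogenic neighbour (C2 is quaternary, C4 is CH2), so only absolute configuration has to be controlled. The fragile groups are the prenyl alkene ortho to a free phenol (acid closes it to a second dimethylchroman), the stilbene-type alkene (light, hydrogenation, oxidants), the electron-rich resorcinol-type ring and the tert-alkyl aryl ether O1–C2. The real difficulty is the order of five different substituents on ring A: substitution of a 5-styrylresorcinol cannot tell C8 from C4a and C6, nor one oxygen from the other. The key step exploits the 1,3-dioxygenation with a carbon substituent between the oxygens. A vinylketene/alkynyl ether benzannulation supplies C7 with its hydroxyl from the ketene carbon, C8 (prenyl) and C8a (O1) from the alkyne carbons, and C4a, C5 (styryl) and C6 from the cyclobutenone. O1 arrives already alkylated by the C2–C3–C4 unit in the R configuration, and C4a is left free, ortho to O1 and para to the C7 hydroxyl, for the closure of ring B.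

## Logic of the disconnections

The C4–C4a bond is cut first, taking 25 back to 24. C4a is the only ring carbon the O1-bound chain can reach, and it is the most nucleophilic position of ring A (ortho to O1, para to the C7 hydroxyl). The electrophile is the terminal carbon of an epoxide whose other carbon is C3. This removes ring B and leaves a monocyclic arene in which C3 is already configured. The forward step must open the epoxide at the primary carbon in a 6-endo sense, must leave the C3–O bond intact, and must be mild enough for the ortho-prenylphenol.

The epoxide C4–O bond is then traced back through the primary sulfonate 23 to diol 22, its acetonide 21 and the free phenol 20. No skeletal bond is cut; the gain is that 20 is exactly what the ring A synthesis delivers. The forward sequence must never break the C3–O bond, which closure by the C3 alkoxide onto C4 ensures. It must also keep the phenol from competing for the sulfonyl chloride, so the phenol is masked as an acetate in 21, and that acetate is lost in the same basic operation that closes the epoxide.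

Ring A of 20 is cut at C7–C8, C8a–C4a and C6–C7, giving 15 and 9. This is the point of greatest simplification: a pentasubstituted arene becomes a four-membered enone and a linear alkynyl ether, each reachable in two or three steps, and the stereocentre travels as a spectator in 9. The forward step needs one regiochemical outcome (the prenyl carbon next to the phenol carbon), which the polarity of the alkynyl ether dictates. It also needs 9 to survive the temperature at which 15 opens. Because 9 is a tert-alkyl alkynyl ether that can fragment by a retro-ene path, it is fed slowly into an excess of hot 15 instead of being heated in bulk.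

In 9 the C(sp)–CH2 bond to the prenyl group is cut, giving the acetylide 8 (made in the flask from 5) and 6. The O–C(sp) bond is then cut back to the tertiary alcohol 3, and the two C–CH3 bonds of the future C2 are cut back to the ester 1. The reason is that 1 is a cheap chiral-pool compound whose stereocentre maps directly onto C3 with the right descriptor. The forward demands are that the Grignard addition does not enolise the α-alkoxy centre, that the diol stays protected as the acetonide through the strongly basic steps, and that the acetylide attacks the primary carbon of 6.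

In 15 the bond between the ring and the styryl group is cut to the vinyllithium 13 (from 12) and the vinylogous ester 11, and 11 is cut across its four-membered ring to 10 and a C2 ketene unit. This reduces the dienone to three small commercial pieces. The forward demands are a halogen–lithium exchange that keeps the E geometry, clean 1,2-addition to 11, and a hydrolysis gentle enough for the dienyl cyclobutenone.

## Other disconnections considered

Alternative 1: The cut is at C5–C6 and C8–C8a, with O1–C8a re-formed after the annulation. In the forward sense the kinetic methyl enolate of 6-methylhept-5-en-2-one A2 would add through C6 to C5 of the cinnamylidene lactone A1. The regenerated enolate at C8 would then attack the lactone carbonyl, and acid would reclose O1 onto C8a to give the hexahydrochromenone A3.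
- In its favour: the chemistry is ionic and run cold, ring B and C3 are present from the start, and A2 brings C6, C7, C8 and the prenyl group in one commercial piece.
- Against it: the dienyl acceptor A1 also offers 1,6-addition at the styryl terminus, and the enolate of A2 can equilibrate to the methylene side. A3 also sits two hydrogens above the arene, so it needs a dehydrogenation in the presence of allylic and benzylic C–H bonds and two oxidisable alkenes, followed by desilylation.
- Structure: both plans fix the substitution pattern by connectivity, so they are equal here. The alternative is the better one in having no late C–C closure of ring B.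
- Mechanism: the alternative is the better one in avoiding a thermally fragile partner. The chosen plan is the better one in reaching the aromatic oxidation level without a redox step.
- Step economy: the end game after A3 (aromatise, desilylate) is shorter than the four steps after 20, but A1 needs several steps from a chiral lactone, so the totals are expected to be similar.

Alternative 2: The cut is at O1–C2 and C3–C4. A chiral phosphoric acid would dehydrate the salicyl alcohol A4 to an ortho-quinone methide, which would take up the isobutenylboronate A5 in an inverse-demand hetero-Diels–Alder reaction to give the 3-borylchroman A6. Retentive oxidation of the C–B bond and desilylation would then give 25.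
- In its favour: ring B and C3 are made in one catalytic, convergent step without a chiral-pool fragment, and the C–B oxidation is mild and stereoretentive. For ring B alone this is the better plan in step count.
- Against it: ring A is not addressed. A4 is itself a pentasubstituted arene, and its hydroxymethyl group must be placed at C4a and not at C6, so the main difficulty is only moved. A5 is a trisubstituted, boron-bearing alkene and a weak partner for an electron-rich quinone methide, and it offers the catalyst no hydrogen-bond handle. The acid also meets a phenol with an ortho prenyl group in A4.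
- Structure: the chosen plan is the better one, because it solves the ring A order.
- Mechanism: the alternative's enantiocontrol rests on a catalyst–substrate match that is uncertain, whereas the chosen plan takes its configuration from 1; the chosen plan is the safer one.
- Step economy: the alternative is equal or better after A4, but worse once the synthesis of A4 is counted.

Alternative 3: The cut is at C4a–C5. Mild acid would turn the cyclic vinylogous ester A7 into its ring dienol ether, C4a would add to the cinnamoyl carbonyl C5, and loss of water would close ring A on the intact pyran to give the silyl ether A8. One desilylation would then give 25.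
- In its favour: the arene is formed at the right oxidation level with every substituent placed by connectivity, ring B and C3 are already in place, and nothing is heated. Its end game (one step after A8) is the better one.
- Against it: A7 is a masked 1,3,5-tricarbonyl compound with an exocyclic enol ether. Its assembly is multi-step and tautomerically ill-defined. Under acid the enol oxygen can close onto C5 to give a pyranone, the enol ether can hydrolyse, and the cinnamoyl enone can take conjugate additions.
- Structure: both plans build ring A from non-aromatic precursors, so they are equal here.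
- Mechanism: the alternative is milder. The chosen plan has a single regiochemical vector (the polarity of the alkynyl ether), where the alternative has several competing carbonyl condensations; the chosen plan is the more predictable.
- Step economy: comparable overall. The chosen plan's fragments 9 and 15 are each made in two or three steps from commercial materials, which A7 is not.

Key step: step 6

Assumption: the dioxolanyl-substituted tert-alkyl alkynyl ether 9 is taken to undergo retro-ene loss more slowly than a tert-butyl analogue but still fast enough near 80 °C to require the slow-addition protocol of step 6.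

## Route

Step 1
Reactants: 1 methyl (4R)-2,2-dimethyl-1,3-dioxolane-4-carboxylate
Product: 3 2-[(4R)-2,2-dimethyl-1,3-dioxolan-4-yl]propan-2-ol, via methyl ketone 2 (not isolated)
Conditions: MeMgBr (2.5 equiv), Et2O, 0 °C → rt; aq. NH4Cl
Reagents that add atoms: methylmagnesium bromide, C[Mg]Br
Why: Double Grignard addition to an ester; addition to ketone 2 is faster than its enolisation at 0 °C, so the α-alkoxy centre should be kept, and the acetonide is inert to the reagent.

Step 2
Reactants: 3 2-[(4R)-2,2-dimethyl-1,3-dioxolan-4-yl]propan-2-ol
Product: 5 (4R)-4-[2-[(E)-1,2-dichloroethenoxy]propan-2-yl]-2,2-dimethyl-1,3-dioxolane, via potassium alkoxide 4 (not isolated)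
Conditions: KH (1.2 equiv), THF, 0 °C → rt; Cl2C=CHCl (1.05 equiv), −50 °C → rt
Reagents that add atoms: trichloroethylene, ClC=C(Cl)Cl
Why: Alkoxide 4 dehydrochlorinates trichloroethylene to dichloroacetylene and adds to it in an anti sense, the standard entry to 1,2-dichlorovinyl ethers that also works for tertiary alkoxides; the stereocentre is not involved.

Step 3
Reactants: 5 (4R)-4-[2-[(E)-1,2-dichloroethenoxy]propan-2-yl]-2,2-dimethyl-1,3-dioxolane; 6 1-bromo-3-methylbut-2-ene (prenyl bromide)
Product: 9 (4R)-2,2-dimethyl-4-[2-(5-methylhex-4-en-1-ynoxy)propan-2-yl]-1,3-dioxolane, via chloroalkynyl ether 7 (not isolated), via lithium alkynyl ether 8 (not isolated)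
Conditions: n-BuLi (2.2 equiv), THF, −78 → −40 °C; then 6, DMPU, −78 °C → rt; chromatography on Et3N-deactivated silica, stored cold
Reagents that add atoms: none
Why: β-Elimination of HCl gives 7 and chlorine–lithium exchange gives acetylide 8, which is alkylated at the unhindered primary carbon of the allylic bromide (SN2 alkylation of a lithium alkoxyacetylide in a dipolar cosolvent); the acetonide and the stereocentre are spectators.

Step 4
Reactants: 10 ethoxyethyne (ethoxyacetylene)
Product: 11 3-ethoxycyclobut-2-en-1-one
Conditions: AcCl (slow addition), Et3N, MeCN, 0 °C → rt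
Reagents that add atoms: acetyl chloride, CC(Cl)=O
Why: Ketene made in the flask by dehydrochlorination of acetyl chloride undergoes [2+2] cycloaddition with the electron-rich alkyne, the ketene carbonyl carbon bonding to the oxygen-free alkyne carbon; this avoids handling ketene gas.

Step 5
Reactants: 12 [(E)-2-bromoethenyl]benzene ((E)-β-bromostyrene); 11 3-ethoxycyclobut-2-en-1-one
Product: 15 3-[(E)-2-phenylethenyl]cyclobut-2-en-1-one, via (E)-styryllithium 13 (not isolated), via lithium cyclobutenolate 14 (not isolated)
Conditions: t-BuLi (2.0 equiv), Et2O, −78 °C; then 11, −78 °C; then 1 M aq. HCl, 0 °C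
Reagents that add atoms: water, O
Why: Bromine–lithium exchange with retention of the E geometry, 1,2-addition to the vinylogous ester and acid hydrolysis with loss of ethanol and water is the standard carbonyl transposition route to 3-substituted cyclobutenones; the carbonyl oxygen of 15 comes from the aqueous acid.

Step 6
Reactants: 15 3-[(E)-2-phenylethenyl]cyclobut-2-en-1-one; 9 (4R)-2,2-dimethyl-4-[2-(5-methylhex-4-en-1-ynoxy)propan-2-yl]-1,3-dioxolane
Product: 20 3-[2-[(4R)-2,2-dimethyl-1,3-dioxolan-4-yl]propan-2-yl]oxy-2-(3-methylbut-2-enyl)-5-[(E)-2-phenylethenyl]phenol, via vinylketene 16 (not isolated), via 4-dienylcyclobutenone 17 (not isolated), via dienylketene 18 (not isolated), via cyclohexadienone 19 (not isolated)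
Conditions: 15 (1.5 equiv), PhMe, 80 °C, 9 added over 6 h by syringe pump; then 110 °C; then K2CO3, MeOH, rt
Reagents that add atoms: none
Why: Heating opens 15 by a conrotatory four-electron electrocyclic cleavage to vinylketene 16, whose carbonyl carbon is attacked by the oxygen-free, nucleophilic alkyne carbon of 9 in a [2+2] cycloaddition that gives cyclobutenone 17. A second four-electron opening gives dienylketene 18, which closes ring A by a disrotatory six-electron electrocyclisation (ketene carbon to the former ring methylene) to cyclohexadienone 19, and tautomerisation gives phenol 20. This is the Danheiser benzannulation of a cyclobutenone with an alkoxyalkyne, a known reaction type. Regiochemistry is the one selectivity needed and follows from the polarisation of the alkynyl ether, so the prenyl carbon ends next to the phenol carbon with the ether oxygen meta to the hydroxyl. No stereocentre is formed in 20 (the ring CH of 17 is transient), and the dioxolane centre, the acetonide and both alkenes are untouched under neutral thermal conditions. The weak point is retro-ene loss of the tert-alkyl group from 9 at the same temperature. Capture of 9 is limited by the opening of 15 and so is zero order in 9, whereas the retro-ene loss is first order in 9, so slow addition of 9 into an excess of hot 15 keeps its standing concentration low and favours benzannulation. The carbonate/methanol work-up cleaves any aryl ester formed from 20 and surplus 16; the intended equation is a 1:1 combination without a co-product.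

Step 7
Reactants: 20 3-[2-[(4R)-2,2-dimethyl-1,3-dioxolan-4-yl]propan-2-yl]oxy-2-(3-methylbut-2-enyl)-5-[(E)-2-phenylethenyl]phenol
Product: 21 [3-[2-[(4R)-2,2-dimethyl-1,3-dioxolan-4-yl]propan-2-yl]oxy-2-(3-methylbut-2-enyl)-5-[(E)-2-phenylethenyl]phenyl] acetate
Conditions: Ac2O, pyridine, DMAP (cat.), CH2Cl2, rt
Reagents that add atoms: acetic anhydride, CC(=O)OC(C)=O
Why: Routine O-acetylation of a phenol; the acetate keeps the phenol from competing in the sulfonylation of step 9 and is removed there without a separate step.

Step 8
Reactants: 21 [3-[2-[(4R)-2,2-dimethyl-1,3-dioxolan-4-yl]propan-2-yl]oxy-2-(3-methylbut-2-enyl)-5-[(E)-2-phenylethenyl]phenyl] acetate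
Product: 22 [3-[(3R)-3,4-dihydroxy-2-methylbutan-2-yl]oxy-2-(3-methylbut-2-enyl)-5-[(E)-2-phenylethenyl]phenyl] acetate
Conditions: AcOH–H2O (4:1), 40 °C
Reagents that add atoms: none
Why: Hydrolysis of a terminal acetonide in aqueous acetic acid; the acid is too weak to protonate the prenyl alkene or to ionise the β-oxygenated tert-alkyl aryl ether, the aryl acetate is stable in this medium, and no bond to C3 is broken.

Step 9
Reactants: 22 [3-[(3R)-3,4-dihydroxy-2-methylbutan-2-yl]oxy-2-(3-methylbut-2-enyl)-5-[(E)-2-phenylethenyl]phenyl] acetate
Product: 24 2-(3-methylbut-2-enyl)-3-[2-[(2R)-oxiran-2-yl]propan-2-yl]oxy-5-[(E)-2-phenylethenyl]phenol, via primary tosylate 23 (not isolated)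
Conditions: TsCl (1.05 equiv), Et3N, Bu2SnO (2 mol%), CH2Cl2, 0 °C → rt; then K2CO3, MeOH, rt
Reagents that add atoms: none
Why: Tin-catalysed sulfonylation is selective for the primary hydroxyl of a terminal 1,2-diol (the secondary one is also neopentyl-like), and carbonate in methanol then closes the epoxide by attack of the C3 alkoxide on the primary carbon and removes the aryl acetate by methanolysis. The C3–O bond is never broken, so the configuration is retained.

Step 10
Reactants: 24 2-(3-methylbut-2-enyl)-3-[2-[(2R)-oxiran-2-yl]propan-2-yl]oxy-5-[(E)-2-phenylethenyl]phenol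
Product: 25 (3R)-2,2-dimethyl-8-(3-methylbut-2-enyl)-5-[(E)-2-phenylethenyl]-3,4-dihydro-2H-chromene-3,7-diol
Conditions: (CF3)2CHOH (HFIP), 0.02 M, 40 °C
Reagents that add atoms: none
Why: The fluorinated alcohol activates the epoxide by hydrogen bonding, and C4a (ortho to the ether oxygen, para to the free phenol) opens it at the terminal carbon in a 6-endo intramolecular Friedel–Crafts epoxide–arene cyclisation, a known reaction of aryl glycidyl ethers that the gem-dimethyl group should assist. The C3–O bond is not touched, so the R configuration from 1 is carried into 25, and the absence of mineral or Lewis acid spares the ortho-prenylphenol and the tert-alkyl aryl ether; the 5-exo mode would need attack at the hindered C3.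

## Compound list

1 | methyl (4R)-2,2-dimethyl-1,3-dioxolane-4-carboxylate | COC(=O)[C@H]1COC(C)(C)O1 | starting material
2 | 1-[(4R)-2,2-dimethyl-1,3-dioxolan-4-yl]ethan-1-one | CC(=O)[C@H]1COC(C)(C)O1 | intermediate
3 | 2-[(4R)-2,2-dimethyl-1,3-dioxolan-4-yl]propan-2-ol | CC(C)(O)[C@H]1COC(C)(C)O1 | intermediate
4 | potassium 2-[(4R)-2,2-dimethyl-1,3-dioxolan-4-yl]propan-2-olate | CC(C)([O-])[C@H]1COC(C)(C)O1.[K+] | intermediate
5 | (4R)-4-[2-[(E)-1,2-dichloroethenoxy]propan-2-yl]-2,2-dimethyl-1,3-dioxolane | Cl/C=C(/Cl)OC(C)(C)[C@H]1COC(C)(C)O1 | intermediate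
6 | 1-bromo-3-methylbut-2-ene | CC(C)=CCBr | starting material
7 | (4R)-4-[2-(2-chloroethynoxy)propan-2-yl]-2,2-dimethyl-1,3-dioxolane | ClC#COC(C)(C)[C@H]1COC(C)(C)O1 | intermediate
8 | [2-[2-[(4R)-2,2-dimethyl-1,3-dioxolan-4-yl]propan-2-yl]oxyethynyl]lithium | [Li]C#COC(C)(C)[C@H]1COC(C)(C)O1 | intermediate
9 | (4R)-2,2-dimethyl-4-[2-(5-methylhex-4-en-1-ynoxy)propan-2-yl]-1,3-dioxolane | CC(C)=CCC#COC(C)(C)[C@H]1COC(C)(C)O1 | intermediate
10 | ethoxyethyne | C#COCC | starting material
11 | 3-ethoxycyclobut-2-en-1-one | CCOC1=CC(=O)C1 | intermediate
12 | [(E)-2-bromoethenyl]benzene | Br/C=C/c1ccccc1 | starting material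
13 | [(E)-2-phenylethenyl]lithium | [Li]/C=C/c1ccccc1 | intermediate
14 | lithium 3-ethoxy-1-[(E)-2-phenylethenyl]cyclobut-2-en-1-olate (racemic at C1) | CCOC1=CC([O-])(/C=C/c2ccccc2)C1.[Li+] | intermediate
15 | 3-[(E)-2-phenylethenyl]cyclobut-2-en-1-one | O=C1C=C(/C=C/c2ccccc2)C1 | intermediate
16 | (4E)-3-methylidene-5-phenylpenta-1,4-dien-1-one | O=C=CC(=C)/C=C/c1ccccc1 | intermediate
17 | 3-[2-[(4R)-2,2-dimethyl-1,3-dioxolan-4-yl]propan-2-yl]oxy-2-(3-methylbut-2-enyl)-4-[(3E)-4-phenylbuta-1,3-dien-2-yl]cyclobut-2-en-1-one (both C4 epimers) | O=C1C(CC=C(C)C)=C(OC(C)(C)[C@H]2COC(C)(C)O2)C1C(=C)/C=C/c1ccccc1 | intermediate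
18 | (3E,6E)-3-[2-[(4R)-2,2-dimethyl-1,3-dioxolan-4-yl]propan-2-yl]oxy-2-(3-methylbut-2-enyl)-5-methylidene-7-phenylhepta-1,3,6-trien-1-one | O=C=C(CC=C(C)C)/C(OC(C)(C)[C@H]1COC(C)(C)O1)=C\C(=C)/C=C/c1ccccc1 | intermediate
19 | 3-[2-[(4R)-2,2-dimethyl-1,3-dioxolan-4-yl]propan-2-yl]oxy-2-(3-methylbut-2-enyl)-5-[(E)-2-phenylethenyl]cyclohexa-2,4-dien-1-one | O=C1CC(/C=C/c2ccccc2)=CC(OC(C)(C)[C@H]2COC(C)(C)O2)=C1CC=C(C)C | intermediate
20 | 3-[2-[(4R)-2,2-dimethyl-1,3-dioxolan-4-yl]propan-2-yl]oxy-2-(3-methylbut-2-enyl)-5-[(E)-2-phenylethenyl]phenol | CC(C)=CCc1c(O)cc(/C=C/c2ccccc2)cc1OC(C)(C)[C@H]1COC(C)(C)O1 | intermediate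
21 | [3-[2-[(4R)-2,2-dimethyl-1,3-dioxolan-4-yl]propan-2-yl]oxy-2-(3-methylbut-2-enyl)-5-[(E)-2-phenylethenyl]phenyl] acetate | CC(C)=CCc1c(OC(C)=O)cc(/C=C/c2ccccc2)cc1OC(C)(C)[C@H]1COC(C)(C)O1 | intermediate
22 | [3-[(3R)-3,4-dihydroxy-2-methylbutan-2-yl]oxy-2-(3-methylbut-2-enyl)-5-[(E)-2-phenylethenyl]phenyl] acetate | CC(C)=CCc1c(OC(C)=O)cc(/C=C/c2ccccc2)cc1OC(C)(C)[C@H](O)CO | intermediate
23 | [(2R)-3-[3-acetyloxy-2-(3-methylbut-2-enyl)-5-[(E)-2-phenylethenyl]phenoxy]-2-hydroxy-3-methylbutyl] 4-methylbenzenesulfonate | CC(C)=CCc1c(OC(C)=O)cc(/C=C/c2ccccc2)cc1OC(C)(C)[C@H](O)COS(=O)(=O)c1ccc(C)cc1 | intermediate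
24 | 2-(3-methylbut-2-enyl)-3-[2-[(2R)-oxiran-2-yl]propan-2-yl]oxy-5-[(E)-2-phenylethenyl]phenol | CC(C)=CCc1c(O)cc(/C=C/c2ccccc2)cc1OC(C)(C)[C@H]1CO1 | intermediate
25 | (3R)-2,2-dimethyl-8-(3-methylbut-2-enyl)-5-[(E)-2-phenylethenyl]-3,4-dihydro-2H-chromene-3,7-diol | CC(C)=CCc1c(O)cc(/C=C/c2ccccc2)c2c1OC(C)(C)[C@H](O)C2 | target

## Step count and least certain steps

Total step count: 10. Longest linear sequence: 8 (steps 1, 2, 3, 6, 7, 8, 9, 10); steps 4 and 5 form the second branch.

**Step 6 (key step).**
- Most likely failure: fragmentation of the alkynyl ether before it is captured. A tert-alkyl alkynyl ether can transfer a methyl hydrogen to the alkyne carbon and leave as an alkene plus a ketene at about the temperature the cyclobutenone needs to open. A second, smaller loss is acylation of the product phenol by surplus vinylketene; the basic methanol work-up corrects that.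
- Fallback: separate ketene formation from heat. It sets out from 9 and returns at 20.
  - Horner–Wadsworth–Emmons olefination of commercial (E)-4-phenylbut-3-en-2-one with triethyl phosphonoacetate gives ethyl (2E,4E)-3-methyl-5-phenylpenta-2,4-dienoate F1.
  - Saponification with LiOH gives (2E,4E)-3-methyl-5-phenylpenta-2,4-dienoic acid F2, and oxalyl chloride gives (2E,4E)-3-methyl-5-phenylpenta-2,4-dienoyl chloride F3.
  - Slow addition of F3 to Et3N and 9 in CH2Cl2 at 0 °C to rt generates 16 by 1,4-dehydrochlorination at the methyl group, and 16 is trapped as 17 below the fragmentation temperature.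
  - 17 no longer contains an alkynyl ether and is then warmed to 80 °C to pass through 18 and 19 to 20.

**Step 10.**
- Most likely failure: incomplete activation of the epoxide, so that solvolysis by the medium competes. If stronger acid is then used, the phenol may close onto the prenyl alkene or the tertiary ether may ionise.
- Fallback: remove the free phenol from the problem and use a stoichiometric Lewis acid at low temperature. It sets out from 24 and returns at 25.
  - Silylation (TBSCl, imidazole, DMF) gives the silyl ether of the epoxide, tert-butyl-dimethyl-[2-(3-methylbut-2-enyl)-3-[2-[(2R)-oxiran-2-yl]propan-2-yl]oxy-5-[(E)-2-phenylethenyl]phenoxy]silane F4.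
  - BF3·OEt2 in CH2Cl2 at −78 °C closes ring B to the 7-O-silyl chromanol F5.
  - Bu4NF in THF releases 25.

**Step 3.**
- Most likely failure: loss of regiocontrol at the allylic electrophile (attack at the tertiary terminus) together with slow C-alkylation of a hindered, weakly nucleophilic alkoxyacetylide, which gives time for base-induced isomerisation of the skipped enyne.
- Fallback: introduce the side chain as allyl and convert it to prenyl later. It sets out from 5 and returns at 20.
  - The acetylide 8 is alkylated with allyl bromide, for which both modes of attack give the same product, the allyl alkynyl ether (4R)-2,2-dimethyl-4-[2-(pent-4-en-1-ynoxy)propan-2-yl]-1,3-dioxolane F6.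
  - F6 is combined with 15 under the conditions of step 6 to give the 2-allylphenol F7.
  - Cross-metathesis of F7 with 2-methylbut-2-ene and the second-generation Grubbs catalyst turns the allyl group into prenyl, giving 20.

**Step 5.**
- Most likely failure: elimination to phenylacetylene competing with the halogen–lithium exchange, and polymerisation of the dienyl cyclobutenone during the acidic hydrolysis.
- Fallback: build the four-membered ring on the preformed enyne. It sets out from 12 and returns at 15.
  - Sonogashira coupling of 12 with ethynyltrimethylsilane (PdCl2(PPh3)2, copper iodide CuI, Et3N) gives trimethyl-[(E)-4-phenylbut-3-en-1-ynyl]silane F8.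
  - K2CO3 in MeOH gives [(E)-but-1-en-3-ynyl]benzene F9.
  - Dichloroketene (Cl3CCOCl, Zn–Cu couple, Et2O) adds across the alkyne to give 4,4-dichloro-3-[(E)-2-phenylethenyl]cyclobut-2-en-1-one F10.
  - Zn, AcOH and TMEDA remove both chlorines to give 15.

## Further compounds

F1 | step 6 | ethyl (2E,4E)-3-methyl-5-phenylpenta-2,4-dienoate | CCOC(=O)/C=C(C)/C=C/c1ccccc1
F2 | step 6 | (2E,4E)-3-methyl-5-phenylpenta-2,4-dienoic acid | OC(=O)/C=C(C)/C=C/c1ccccc1
F3 | step 6 | (2E,4E)-3-methyl-5-phenylpenta-2,4-dienoyl chloride | ClC(=O)/C=C(C)/C=C/c1ccccc1
F4 | step 10 | tert-butyl-dimethyl-[2-(3-methylbut-2-enyl)-3-[2-[(2R)-oxiran-2-yl]propan-2-yl]oxy-5-[(E)-2-phenylethenyl]phenoxy]silane | CC(C)=CCc1c(O[Si](C)(C)C(C)(C)C)cc(/C=C/c2ccccc2)cc1OC(C)(C)[C@H]1CO1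
F5 | step 10 | (3R)-7-[tert-butyl(dimethyl)silyl]oxy-2,2-dimethyl-8-(3-methylbut-2-enyl)-5-[(E)-2-phenylethenyl]-3,4-dihydro-2H-chromen-3-ol | CC(C)=CCc1c(O[Si](C)(C)C(C)(C)C)cc(/C=C/c2ccccc2)c2c1OC(C)(C)[C@H](O)C2
F6 | step 3 | (4R)-2,2-dimethyl-4-[2-(pent-4-en-1-ynoxy)propan-2-yl]-1,3-dioxolane | C=CCC#COC(C)(C)[C@H]1COC(C)(C)O1
F7 | step 3 | 3-[2-[(4R)-2,2-dimethyl-1,3-dioxolan-4-yl]propan-2-yl]oxy-5-[(E)-2-phenylethenyl]-2-prop-2-enylphenol | C=CCc1c(O)cc(/C=C/c2ccccc2)cc1OC(C)(C)[C@H]1COC(C)(C)O1
F8 | step 5 | trimethyl-[(E)-4-phenylbut-3-en-1-ynyl]silane | C[Si](C)(C)C#C/C=C/c1ccccc1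
F9 | step 5 | [(E)-but-1-en-3-ynyl]benzene | C#C/C=C/c1ccccc1
F10 | step 5 | 4,4-dichloro-3-[(E)-2-phenylethenyl]cyclobut-2-en-1-one | O=C1C=C(/C=C/c2ccccc2)C1(Cl)Cl
A1 | alternative 1 | (3E,5R)-5-[tert-butyl(dimethyl)silyl]oxy-6,6-dimethyl-3-[(E)-3-phenylprop-2-enylidene]oxan-2-one | O=C1OC(C)(C)[C@H](O[Si](C)(C)C(C)(C)C)C/C1=C\C=C\c1ccccc1
A2 | alternative 1 | 6-methylhept-5-en-2-one | CC(=O)CCC=C(C)C
A3 | alternative 1 | (3R)-3-[tert-butyl(dimethyl)silyl]oxy-2,2-dimethyl-8-(3-methylbut-2-enyl)-5-[(E)-2-phenylethenyl]-2,3,4,4a,5,6-hexahydrochromen-7-one (C4a and C5 epimers) | CC(C)=CCC1=C2OC(C)(C)[C@H](O[Si](C)(C)C(C)(C)C)CC2C(/C=C/c2ccccc2)CC1=O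
A4 | alternative 2 | 2-(hydroxymethyl)-6-(3-methylbut-2-enyl)-3-[(E)-2-phenylethenyl]-5-tri(propan-2-yl)silyloxyphenol | CC(C)=CCc1c(O[Si](C(C)C)(C(C)C)C(C)C)cc(/C=C/c2ccccc2)c(CO)c1O
A5 | alternative 2 | 4,4,5,5-tetramethyl-2-(2-methylprop-1-enyl)-1,3,2-dioxaborolane | CC(C)=CB1OC(C)(C)C(C)(C)O1
A6 | alternative 2 | [(3R)-2,2-dimethyl-8-(3-methylbut-2-enyl)-5-[(E)-2-phenylethenyl]-3-(4,4,5,5-tetramethyl-1,3,2-dioxaborolan-2-yl)-3,4-dihydro-2H-chromen-7-yl]oxy-tri(propan-2-yl)silane | CC(C)=CCc1c(O[Si](C(C)C)(C(C)C)C(C)C)cc(/C=C/c2ccccc2)c2c1OC(C)(C)[C@H](B1OC(C)(C)C(C)(C)O1)C2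
A7 | alternative 3 | (1E)-6-[(5R)-5-[tert-butyl(dimethyl)silyl]oxy-6,6-dimethyloxan-2-ylidene]-9-methyl-1-phenyldeca-1,8-diene-3,5-dione | CC(C)=CCC(C(=O)CC(=O)/C=C/c1ccccc1)=C1CC[C@@H](O[Si](C)(C)C(C)(C)C)C(C)(C)O1
A8 | alternative 3 | (3R)-3-[tert-butyl(dimethyl)silyl]oxy-2,2-dimethyl-8-(3-methylbut-2-enyl)-5-[(E)-2-phenylethenyl]-3,4-dihydro-2H-chromen-7-ol | CC(C)=CCc1c(O)cc(/C=C/c2ccccc2)c2c1OC(C)(C)[C@H](O[Si](C)(C)C(C)(C)C)C2
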